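## Retrosynthetic overview

1. The target is read as an all-cis (2S,3S,4R) 4-arylflavan-3-ol (upper unit, rings A/C/B) joined through C4 to C8 of a (2R,3R,4S)-flavan-3,4-diol (lower unit, rings D/F/E). End game: debenzylation ⇐ hydrolysis of a C4 thioether on ring F ⇐ inversion of C3 on ring C by oxidation and hydride reduction.
2. Enabling feature: C4 of ring C is a diarylmethine carbon bonded to C4a of ring A and to C8 of ring D. Both ring carbons are ortho/para to three oxygens, so both bonds trace back to one aldehyde carbon and the same oxygens stabilize a C4 cation.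
3. Key disconnection: an acyclic (2S,3S)-2-silyloxy-3-aryloxy-3-arylpropanal plus a ring-D nucleophile give the protected dimer in one Lewis-acid cascade. Ring C closes by the C4–C4a bond, then the C4–C8(D) bond forms and C4 is set.
4. Aldehyde: (E)-cinnamyl alcohol, Sharpless epoxidation, phenoxide opening (O1–C2 bond, inversion), silylation, Swern oxidation. Nucleophile: (−)-epicatechin, benzylation, DDQ oxidation at C4, thiol exchange (acid-stable mask of the ring-F C4 hydroxyl).
5. Ring order: rings A, B, D, E and F arrive preformed (A, B as bought arenes; D, E, F in epicatechin); ring C is the only ring made, in step 11.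

Key step: step 11

Assumption: the descriptors of the structure are taken at face value, i.e. upper unit (2S,3S,4R) with 2-aryl, 3-OH and 4-aryl all cis (ent-epicatechin series), lower unit (2R,3R,4S) with 2,3-cis-3,4-trans (4β-hydroxy-epicatechin).

## Route

Step 1
Reactants: 1 3,4-bis(benzyloxy)benzaldehyde
Product: 2 ethyl (E)-3-[3,4-bis(benzyloxy)phenyl]prop-2-enoate
Conditions: (EtO)2P(O)CH2CO2Et, NaH, THF, 0 °C → rt
Reagents that add atoms: triethyl phosphonoacetate CCOC(=O)CP(=O)(OCC)OCC
Why: Horner–Wadsworth–Emmons olefination of an aromatic aldehyde with a stabilized phosphonate anion should give the (E)-cinnamate almost exclusively.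

Step 2
Reactants: 2 ethyl (E)-3-[3,4-bis(benzyloxy)phenyl]prop-2-enoate
Product: 3 (E)-3-[3,4-bis(benzyloxy)phenyl]prop-2-en-1-ol
Conditions: i-Bu2AlH, CH2Cl2, −78 °C; Rochelle salt work-up
Reagents that add atoms: none
Why: 1,2-reduction of the unsaturated ester by the aluminium hydride should give the allylic alcohol without touching the alkene or the benzyl ethers.

Step 3
Reactants: 3 (E)-3-[3,4-bis(benzyloxy)phenyl]prop-2-en-1-ol
Product: 4 [(2R,3R)-3-[3,4-bis(benzyloxy)phenyl]oxiran-2-yl]methanol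
Conditions: Ti(Oi-Pr)4 (cat.), D-(−)-diethyl tartrate (cat.), t-BuOOH, 4 Å MS, CH2Cl2, −20 °C
Reagents that add atoms: tert-butyl hydroperoxide CC(C)(C)OO
Why: Sharpless asymmetric epoxidation of the (E)-allylic alcohol with the D-tartrate ligand should deliver oxygen to the face that gives the (2R,3R)-trans-epoxide; the electron-rich epoxide is taken on without delay.

Step 4
Reactants: 4 [(2R,3R)-3-[3,4-bis(benzyloxy)phenyl]oxiran-2-yl]methanol; 5 3,5-bis(benzyloxy)phenol
Product: 6 (2R,3S)-3-[3,5-bis(benzyloxy)phenoxy]-3-[3,4-bis(benzyloxy)phenyl]propane-1,2-diol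
Conditions: Cs2CO3 (0.3 equiv), DMF, 60 °C
Reagents that add atoms: none
Why: SN2 opening of the 3-aryl-2,3-epoxy alcohol by the phenoxide at the benzylic carbon, a known regiochemistry for this epoxide class, should proceed with inversion and set the (S) aryl ether carbon that becomes C2 of ring C (O1–C2 bond formed here).

Step 5
Reactants: 6 (2R,3S)-3-[3,5-bis(benzyloxy)phenoxy]-3-[3,4-bis(benzyloxy)phenyl]propane-1,2-diol
Product: 7 1,2-bis(triethylsilyl) ether of 6
Conditions: Et3SiCl, imidazole, DMF, 0 °C → rt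
Reagents that add atoms: chlorotriethylsilane CC[Si](CC)(CC)Cl
Why: standard silylation of both hydroxyl groups prepares the selective oxidation and installs the bulky C3–O group that later directs C4.

Step 6
Reactants: 7 1,2-bis(triethylsilyl) ether of 6
Product: 8 (2S,3S)-3-[3,5-bis(benzyloxy)phenoxy]-3-[3,4-bis(benzyloxy)phenyl]-2-(triethylsilyloxy)propanal
Conditions: (COCl)2, DMSO, CH2Cl2, −78 → −40 °C; then Et3N, −78 °C
Reagents that add atoms: none
Why: Swern conditions are known to convert primary triethylsilyl ethers directly into aldehydes while secondary ones survive, and the low temperature should prevent α-epimerization and β-elimination of the aryloxy group.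

Step 7
Reactants: 9 (−)-epicatechin
Product: 10 5,7,3',4'-tetra-O-benzyl-(−)-epicatechin
Conditions: BnBr, K2CO3, DMF, 0 °C → rt
Reagents that add atoms: benzyl bromide BrCc1ccccc1
Why: Williamson etherification with the weak base should benzylate the four phenols and leave the secondary alcohol and both stereocenters untouched.

Step 8
Reactants: 10 5,7,3',4'-tetra-O-benzyl-(−)-epicatechin
Product: 11 3,5,7,3',4'-penta-O-benzyl-(−)-epicatechin
Conditions: NaH, BnBr, Bu4NI (cat.), DMF, 0 °C → rt
Reagents that add atoms: benzyl bromide BrCc1ccccc1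
Why: Williamson etherification of the C3 alkoxide gives a non-participating ether that keeps this alcohol out of the later oxidation and falls off in the final hydrogenolysis.

Step 9
Reactants: 11 3,5,7,3',4'-penta-O-benzyl-(−)-epicatechin
Product: 12 (2R,3R,4S)-penta-O-benzyl-4β-(2-ethoxyethoxy)epicatechin
Conditions: DDQ, EtOCH2CH2OH, CH2Cl2, rt
Reagents that add atoms: 2-ethoxyethanol CCOCCO
Why: DDQ hydride abstraction at the benzylic C4 of benzylated flavan-3-ols is established, and the alcohol should capture the C4 cation on the face trans to the axial C3 ether (4β).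

Step 10
Reactants: 12 (2R,3R,4S)-penta-O-benzyl-4β-(2-ethoxyethoxy)epicatechin
Product: 13 (2R,3S,4S)-penta-O-benzyl-4β-(2,6-dimethylphenylsulfanyl)epicatechin
Conditions: 2,6-Me2C6H3SH, BF3·OEt2 (cat.), CH2Cl2, −78 → −40 °C
Reagents that add atoms: 2,6-dimethylbenzenethiol Cc1cccc(C)c1S
Why: Lewis-acid SN1 exchange through the C4 cation should place the thiol trans to the C3 ether and gives a soft C–S bond that hard Lewis acids do not ionize, so it masks the ring-F C4 hydroxyl through the key step.

Step 11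
Reactants: 8 (2S,3S)-3-[3,5-bis(benzyloxy)phenoxy]-3-[3,4-bis(benzyloxy)phenyl]-2-(triethylsilyloxy)propanal; 13 (2R,3S,4S)-penta-O-benzyl-4β-(2,6-dimethylphenylsulfanyl)epicatechin
Product: 16 3-O-triethylsilyl-tetra-O-benzyl-ent-catechin-(4β→8)-[penta-O-benzyl-4β-(2,6-dimethylphenylsulfanyl)epicatechin]; upper unit (2S,3R,4R), via flavan-4-ol 14 (not isolated), via flavan-4-yl cation 15 (not isolated)
Conditions: BF3·OEt2 (0.5 equiv), 13 (2.5 equiv), 4 Å MS, CH2Cl2, −78 → −30 °C, slow addition of 8
Reagents that add atoms: none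
Why: Proposed new method: BF3 activation of the aldehyde of 8 should let the ortho carbon of the phloroglucinol ether (future C4a, ortho/para to three oxygens and equivalent by symmetry to its twin) attack the carbonyl carbon in a 6-exo-trig Friedel–Crafts hydroxyalkylation that closes ring C and gives flavan-4-ol 14; the closest known reaction types are the Lewis-acid cyclization of 3-aryloxypropanals to chroman-4-ols and the Lewis-acid C4 arylation of 4-oxygenated flavan-3-ols used for procyanidins. The same ring-A oxygens (O1, O5, O7) should then drive ionization of the C4–O bond to the flavan-4-yl cation 15, the electrophile presumed in proanthocyanidin biosynthesis, which is captured by C8 of ring D of 13 in an intermolecular Friedel–Crafts alkylation that closes no further ring. C4 is the only new stereocenter: the bulky C3 silyloxy group sits on the face opposite the C2 aryl group and should send the large flavanyl nucleophile to the other face, giving the 3,4-trans, 2,4-cis arrangement (4R) seen in catechin-series couplings. The step needs ring closure before intermolecular attack (secured by the intramolecular six-membered mode and slow addition of 8 to excess 13), C8 over C6 attack on ring D (the known preference of benzylated flavan-3-ols) and survival of the thioether of 13 (soft C–S bond, hard boron Lewis acid, low temperature). C2 and C3 of 8 are not touched and are carried through; unreacted 13 is recovered.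

Step 12
Reactants: 16 3-O-triethylsilyl-tetra-O-benzyl-ent-catechin-(4β→8)-[penta-O-benzyl-4β-(2,6-dimethylphenylsulfanyl)epicatechin]
Product: 17 tetra-O-benzyl-ent-catechin-(4β→8)-[penta-O-benzyl-4β-(2,6-dimethylphenylsulfanyl)epicatechin]; upper unit (2S,3R,4R) with free C3–OH
Conditions: HF·pyridine, pyridine, THF, 0 °C → rt
Reagents that add atoms: none
Why: buffered fluoride desilylation should free the only silyl ether without ionizing the thioether or the interflavan bond.

Step 13
Reactants: 17 tetra-O-benzyl-ent-catechin-(4β→8)-[penta-O-benzyl-4β-(2,6-dimethylphenylsulfanyl)epicatechin]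
Product: 18 the C3 ketone of 17 (flavan-3-one upper unit; 2S,4R)
Conditions: Dess–Martin periodinane, pyridine, CH2Cl2, 0 °C → rt
Reagents that add atoms: none
Why: Dess–Martin oxidation, the established way to flavan-3-ones from benzylated catechins, should oxidize the single free alcohol under buffered conditions that tolerate the sulfide and leave C2 and C4 unepimerized.

Step 14
Reactants: 18 the C3 ketone of 17
Product: 19 tetra-O-benzyl-ent-epicatechin-(4β→8)-[penta-O-benzyl-4β-(2,6-dimethylphenylsulfanyl)epicatechin]; upper unit (2S,3S,4R), all-cis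
Conditions: LiBH(s-Bu)3, THF, −78 °C; then H2O (no peroxide work-up)
Reagents that add atoms: none
Why: the bulky borohydride, as in the known flavan-3-one to epicatechin reduction, should add from the face opposite the two cis aryl groups at C2 and C4, so the new C3 hydroxyl ends up cis to both (3S).

Step 15
Reactants: 19 tetra-O-benzyl-ent-epicatechin-(4β→8)-[penta-O-benzyl-4β-(2,6-dimethylphenylsulfanyl)epicatechin]
Product: 20 tetra-O-benzyl-ent-epicatechin-(4β→8)-[(2R,3R,4S)-penta-O-benzyl-4β-hydroxyepicatechin]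
Conditions: AgBF4, 2,6-di-tert-butylpyridine, THF/H2O, −20 → 0 °C
Reagents that add atoms: water O
Why: thiophilic activation of a flavan C4 thioether by a silver salt is a known way to the C4 cation, and water should add trans to the axial C3 benzyloxy group (4β, 4S) while the hindered base keeps the acid-labile product from re-ionizing.

Step 16
Reactants: 20 tetra-O-benzyl-ent-epicatechin-(4β→8)-[(2R,3R,4S)-penta-O-benzyl-4β-hydroxyepicatechin]
Product: 21 CNP0114173.1
Conditions: H2 (1 atm), Pd(OH)2/C, NaHCO3, THF/MeOH, rt, short contact time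
Reagents that add atoms: none
Why: hydrogenolysis should remove all nine benzyl ethers, and the bicarbonate buffer is meant to suppress acid-assisted loss of the benzylic ring-F C4 hydroxyl; no stereocenter is touched.

## Compound list

1 | 3,4-bis(benzyloxy)benzaldehyde | O=Cc1ccc(OCc2ccccc2)c(OCc2ccccc2)c1 | starting material
2 | ethyl (E)-3-[3,4-bis(benzyloxy)phenyl]prop-2-enoate | CCOC(=O)/C=C/c1ccc(OCc2ccccc2)c(OCc2ccccc2)c1 | intermediate
3 | (E)-3-[3,4-bis(benzyloxy)phenyl]prop-2-en-1-ol | OC/C=C/c1ccc(OCc2ccccc2)c(OCc2ccccc2)c1 | intermediate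
4 | [(2R,3R)-3-[3,4-bis(benzyloxy)phenyl]oxiran-2-yl]methanol | OC[C@H]1O[C@@H]1c1ccc(OCc2ccccc2)c(OCc2ccccc2)c1 | intermediate
5 | 3,5-bis(benzyloxy)phenol | Oc1cc(OCc2ccccc2)cc(OCc2ccccc2)c1 | starting material
6 | (2R,3S)-3-[3,5-bis(benzyloxy)phenoxy]-3-[3,4-bis(benzyloxy)phenyl]propane-1,2-diol | OC[C@@H](O)[C@H](c1ccc(OCc2ccccc2)c(OCc2ccccc2)c1)Oc1cc(OCc2ccccc2)cc(OCc2ccccc2)c1 | intermediate
7 | 1,2-bis(triethylsilyl) ether of 6 | CC[Si](CC)(CC)OC[C@@H](O[Si](CC)(CC)CC)[C@H](c1ccc(OCc2ccccc2)c(OCc2ccccc2)c1)Oc1cc(OCc2ccccc2)cc(OCc2ccccc2)c1 | intermediate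
8 | (2S,3S)-3-[3,5-bis(benzyloxy)phenoxy]-3-[3,4-bis(benzyloxy)phenyl]-2-(triethylsilyloxy)propanal | O=C[C@@H](O[Si](CC)(CC)CC)[C@H](c1ccc(OCc2ccccc2)c(OCc2ccccc2)c1)Oc1cc(OCc2ccccc2)cc(OCc2ccccc2)c1 | intermediate
9 | (−)-epicatechin, (2R,3R) | Oc1cc(O)c2c(c1)O[C@H](c1ccc(O)c(O)c1)[C@H](O)C2 | starting material
10 | 5,7,3',4'-tetra-O-benzyl-(−)-epicatechin | c1ccccc1COc1cc(OCc3ccccc3)c2c(c1)O[C@H](c1ccc(OCc3ccccc3)c(OCc3ccccc3)c1)[C@H](O)C2 | intermediate
11 | 3,5,7,3',4'-penta-O-benzyl-(−)-epicatechin | c1ccccc1COc1cc(OCc3ccccc3)c2c(c1)O[C@H](c1ccc(OCc3ccccc3)c(OCc3ccccc3)c1)[C@H](OCc3ccccc3)C2 | intermediate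
12 | (2R,3R,4S)-penta-O-benzyl-4β-(2-ethoxyethoxy)epicatechin | c1ccccc1COc1cc(OCc3ccccc3)c2c(c1)O[C@H](c1ccc(OCc3ccccc3)c(OCc3ccccc3)c1)[C@H](OCc3ccccc3)[C@H]2OCCOCC | intermediate
13 | (2R,3S,4S)-penta-O-benzyl-4β-(2,6-dimethylphenylsulfanyl)epicatechin | c1ccccc1COc1cc(OCc3ccccc3)c2c(c1)O[C@H](c1ccc(OCc3ccccc3)c(OCc3ccccc3)c1)[C@H](OCc3ccccc3)[C@H]2Sc1c(C)cccc1C | intermediate
14 | (2S,3R)-5,7,3',4'-tetra-O-benzyl-3-O-triethylsilylflavan-3,4-diol (flavan-4-ol formed in the flask in step 11; either C4 epimer) | c1ccccc1COc1cc(OCc3ccccc3)c2c(c1)O[C@@H](c1ccc(OCc3ccccc3)c(OCc3ccccc3)c1)[C@H](O[Si](CC)(CC)CC)C2O | intermediate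
15 | (2S,3R)-5,7,3',4'-tetra-O-benzyl-3-triethylsilyloxyflavan-4-yl cation (formed in the flask in step 11) | c1ccccc1COc1cc(OCc3ccccc3)c2c(c1)O[C@@H](c1ccc(OCc3ccccc3)c(OCc3ccccc3)c1)[C@H](O[Si](CC)(CC)CC)[CH+]2 | intermediate
16 | 3-O-triethylsilyl-tetra-O-benzyl-ent-catechin-(4β→8)-[penta-O-benzyl-4β-(2,6-dimethylphenylsulfanyl)epicatechin]; upper (2S,3R,4R), lower (2R,3S,4S) | c1ccccc1COc1cc(OCc3ccccc3)c2c(c1)O[C@@H](c1ccc(OCc3ccccc3)c(OCc3ccccc3)c1)[C@H](O[Si](CC)(CC)CC)[C@H]2c1c(OCc3ccccc3)cc(OCc3ccccc3)c2c1O[C@H](c1ccc(OCc3ccccc3)c(OCc3ccccc3)c1)[C@H](OCc3ccccc3)[C@H]2Sc1c(C)cccc1C | intermediate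
17 | tetra-O-benzyl-ent-catechin-(4β→8)-[penta-O-benzyl-4β-(2,6-dimethylphenylsulfanyl)epicatechin]; upper (2S,3R,4R) | c1ccccc1COc1cc(OCc3ccccc3)c2c(c1)O[C@@H](c1ccc(OCc3ccccc3)c(OCc3ccccc3)c1)[C@H](O)[C@H]2c1c(OCc3ccccc3)cc(OCc3ccccc3)c2c1O[C@H](c1ccc(OCc3ccccc3)c(OCc3ccccc3)c1)[C@H](OCc3ccccc3)[C@H]2Sc1c(C)cccc1C | intermediate
18 | C3 ketone of 17; upper unit (2S,4R)-flavan-3-one | c1ccccc1COc1cc(OCc3ccccc3)c2c(c1)O[C@@H](c1ccc(OCc3ccccc3)c(OCc3ccccc3)c1)C(=O)[C@H]2c1c(OCc3ccccc3)cc(OCc3ccccc3)c2c1O[C@H](c1ccc(OCc3ccccc3)c(OCc3ccccc3)c1)[C@H](OCc3ccccc3)[C@H]2Sc1c(C)cccc1C | intermediate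
19 | tetra-O-benzyl-ent-epicatechin-(4β→8)-[penta-O-benzyl-4β-(2,6-dimethylphenylsulfanyl)epicatechin]; upper (2S,3S,4R) all-cis | c1ccccc1COc1cc(OCc3ccccc3)c2c(c1)O[C@@H](c1ccc(OCc3ccccc3)c(OCc3ccccc3)c1)[C@@H](O)[C@H]2c1c(OCc3ccccc3)cc(OCc3ccccc3)c2c1O[C@H](c1ccc(OCc3ccccc3)c(OCc3ccccc3)c1)[C@H](OCc3ccccc3)[C@H]2Sc1c(C)cccc1C | intermediate
20 | tetra-O-benzyl-ent-epicatechin-(4β→8)-[(2R,3R,4S)-penta-O-benzyl-4β-hydroxyepicatechin] | c1ccccc1COc1cc(OCc3ccccc3)c2c(c1)O[C@@H](c1ccc(OCc3ccccc3)c(OCc3ccccc3)c1)[C@@H](O)[C@H]2c1c(OCc3ccccc3)cc(OCc3ccccc3)c2c1O[C@H](c1ccc(OCc3ccccc3)c(OCc3ccccc3)c1)[C@H](OCc3ccccc3)[C@H]2O | intermediate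
21 | CNP0114173.1 | Oc1cc(O)c2c(c1)O[C@@H](c1ccc(O)c(O)c1)[C@@H](O)[C@H]2c1c(O)cc(O)c2c1O[C@H](c1ccc(O)c(O)c1)[C@H](O)[C@H]2O | target

## Step count and risks

Total step count: 16. Longest linear sequence: 12 steps (steps 1–6, then 11–16); the nucleophile branch (steps 7–10) joins at step 11.

**Step 11 (proposed new method).** Four processes may defeat it:
- intermolecular hydroxyalkylation of ring D by the aldehyde before ring C has closed, which would hand C4 control to an uncontrolled cyclization;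
- self-condensation of the flavan-4-yl cation with ring A of another molecule;
- β-elimination of the aryloxy group or α-epimerization of the aldehyde under the Lewis acid;
- incomplete facial selectivity at C4.

The fallback uses known chemistry throughout and still closes ring C by the C4–C4a bond. It sets out from diol 6. Mitsunobu cyclodehydration (PPh3, DIAD, toluene) with activation of the primary hydroxyl should give the terminal epoxide (R)-2-{(S)-[3,5-bis(benzyloxy)phenoxy][3,4-bis(benzyloxy)phenyl]methyl}oxirane F1. The AuCl3/AgOTf-catalysed 6-endo epoxide–arene cyclization, an established entry to catechins, should then give 5,7,3',4'-tetra-O-benzyl-ent-catechin F2. Silylation (Et3SiCl, imidazole) gives its 3-O-triethylsilyl ether F3, and DDQ with 2-ethoxyethanol gives the 4-(2-ethoxyethoxy) derivative F4. BF3·OEt2-promoted coupling of F4 with 13 should then come back to the route at 16.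

**Step 14.** The basic hydride may enolize ketone 18 toward the doubly benzylic C4, or 18 may already epimerize at C4 during its formation; either process erodes the 2,4-cis relationship on which the facial selectivity rests. The fallback sets out from 18 and comes back at 19. It replaces the kinetic, substrate-controlled hydride addition by a Noyori transfer hydrogenation under dynamic kinetic resolution (RuCl(p-cymene)[TsDPEN], HCO2H/Et3N, with the ligand enantiomer matched to hydride delivery on the face opposite the aryl groups). C4 is allowed to equilibrate through the enol while the catalyst should reduce only the 2,4-cis epimer from its open face. No new compound is made.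

**Step 16.** Hydrogenolysis may also cleave the electron-rich benzylic C4–OH bond of ring F, or the hydroxyl may ionize on the catalyst surface and the product oligomerize. The fallback sets out from 20. Silylation (Et3SiOTf, 2,6-lutidine, CH2Cl2, −78 °C) should give the nona-O-benzyl 3,4'-bis-O-triethylsilyl ether F5, in which the benzylic oxygen is shielded. Hydrogenolysis (H2, Pd(OH)2/C) then gives the debenzylated 3,4'-bis-O-triethylsilyl compound F6, and pyridine-buffered HF·pyridine removes the two silyl groups to come back at 21.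

Further compounds
F1 | step 11 | (R)-2-{(S)-[3,5-bis(benzyloxy)phenoxy][3,4-bis(benzyloxy)phenyl]methyl}oxirane | C1O[C@H]1[C@H](c1ccc(OCc2ccccc2)c(OCc2ccccc2)c1)Oc1cc(OCc2ccccc2)cc(OCc2ccccc2)c1
F2 | step 11 | (2S,3R)-5,7,3',4'-tetra-O-benzyl-ent-catechin | c1ccccc1COc1cc(OCc3ccccc3)c2c(c1)O[C@@H](c1ccc(OCc3ccccc3)c(OCc3ccccc3)c1)[C@H](O)C2
F3 | step 11 | (2S,3R)-5,7,3',4'-tetra-O-benzyl-3-O-triethylsilyl-ent-catechin | c1ccccc1COc1cc(OCc3ccccc3)c2c(c1)O[C@@H](c1ccc(OCc3ccccc3)c(OCc3ccccc3)c1)[C@H](O[Si](CC)(CC)CC)C2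
F4 | step 11 | (2S,3R)-5,7,3',4'-tetra-O-benzyl-4-(2-ethoxyethoxy)-3-O-triethylsilyl-ent-catechin (C4 configuration immaterial) | c1ccccc1COc1cc(OCc3ccccc3)c2c(c1)O[C@@H](c1ccc(OCc3ccccc3)c(OCc3ccccc3)c1)[C@H](O[Si](CC)(CC)CC)C2OCCOCC
F0 | step 14 | none | none
F5 | step 16 | nona-O-benzyl 3,4'-bis-O-triethylsilyl ether of 20 | c1ccccc1COc1cc(OCc3ccccc3)c2c(c1)O[C@@H](c1ccc(OCc3ccccc3)c(OCc3ccccc3)c1)[C@@H](O[Si](CC)(CC)CC)[C@H]2c1c(OCc3ccccc3)cc(OCc3ccccc3)c2c1O[C@H](c1ccc(OCc3ccccc3)c(OCc3ccccc3)c1)[C@H](OCc3ccccc3)[C@H]2O[Si](CC)(CC)CC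
F6 | step 16 | 3,4'-bis-O-triethylsilyl ether of 21 | Oc1cc(O)c2c(c1)O[C@@H](c1ccc(O)c(O)c1)[C@@H](O[Si](CC)(CC)CC)[C@H]2c1c(O)cc(O)c2c1O[C@H](c1ccc(O)c(O)c1)[C@H](O)[C@H]2O[Si](CC)(CC)CC
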